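**Plan**
- The retrosynthesis cuts one C–C bond, C14–C15 of the docosanoyl chain (C1 = ester carbonyl). This gives an octyl radical and the ω-radical of benzyl tetradecanoate, each traced back to a carboxylic acid that loses CO2: nonanoic acid and the monobenzyl ester of pentadecanedioic acid.
- The enabling feature is that C14 and C15 are plain CH2 groups in an unbranched polymethylene chain, twelve methylenes away from the ester. Both radicals are therefore unstabilised primary alkyl radicals that couple at an anode instead of being oxidised further, and the benzyl ester is a non-ionisable spectator.
- The two unlike ends of the half-ester come from the 16-membered ring of ω-pentadecalactone. Opening it puts the benzyl group on the C1 carboxyl and frees the C15 alcohol, which is oxidised to the carboxyl group that serves as a traceless radical precursor.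
- Forward order: ring opening and benzylation (step 1), alcohol-to-acid oxidation (step 2), anodic decarboxylative cross-coupling joining the C8 and C14 pieces (step 3).
- Stereochemistry: the target has no stereocentre and no C=C bond. It is achiral, so the structure given is a single compound and no stereocontrol is needed.

Key step: step 3

**Step 1**
Reactants: 1 ω-pentadecalactone (oxacyclohexadecan-2-one)
Product: 3 benzyl 15-hydroxypentadecanoate, via potassium 15-hydroxypentadecanoate 2 (not isolated)
Conditions: KOH (1.0 equiv), MeOH/H2O 9:1, reflux; evaporate and dry (toluene azeotrope); then BnBr (1.1 equiv), Bu4NI (cat.), DMF, 50 °C
Reagents that add atoms: potassium hydroxide, [K+].[OH-]; benzyl bromide, BrCc1ccccc1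
Why: Saponification of the macrolactone gives the carboxylate, and SN2 O-alkylation of that carboxylate by benzyl bromide in DMF should be selective over the neutral primary alcohol, because no base strong enough to deprotonate the alcohol is present and a 16-membered ring does not reclose under these conditions.

**Step 2**
Reactants: 3 benzyl 15-hydroxypentadecanoate
Product: 5 15-(benzyloxy)-15-oxopentadecanoic acid, via benzyl 15-oxopentadecanoate 4 (not isolated)
Conditions: TEMPO (0.2 equiv), PhI(OAc)2 (2.2 equiv), CH2Cl2/MeCN/H2O, rt
Reagents that add atoms: water, O
Why: Oxoammonium-mediated (TEMPO/PhI(OAc)2) oxidation should take the primary alcohol to aldehyde 4, whose hydrate is oxidised again to the acid; the conditions are mild and non-basic, so the benzyl ester and its benzylic CH2 should be untouched.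

**Step 3**
Reactants: 5 15-(benzyloxy)-15-oxopentadecanoic acid; 6 nonanoic acid (5 equiv)
Product: 9 benzyl docosanoate, via octyl radical 7 (not isolated), via 14-(benzyloxy)-14-oxotetradecyl radical 8 (not isolated)
Conditions: undivided cell, smooth Pt anode and cathode, constant current (ca. 0.25 A cm-2), KOH (10 mol % of total acid), acetone, 35–40 °C, polarity reversed from time to time, stopped before the acid is exhausted
Reagents that add atoms: none
Why: In this mixed Kolbe electrolysis both carboxylates are oxidised by one electron at the Pt anode, the acyloxy radicals lose CO2 at once, and octyl radical 7 and the primary ω-radical 8, which build up in the anode layer, should combine head to head to form the C14–C15 CH2–CH2 bond while the carboxyl protons are reduced to H2 at the cathode. The closest known reaction type is the Kolbe cross-coupling of a dicarboxylic acid half-ester with a fatty acid, the classical electrochemical chain-extension route to long-chain esters. No ring is closed and no stereocentre is formed. The step needs the radical (Kolbe) pathway over further oxidation to cations (Hofer–Moest pathway) and cross-coupling over homo-coupling: the first is secured by both radicals being unbranched primary alkyl radicals without an α-heteroatom or α-branch, together with smooth Pt, high current density and a weakly acidic, nearly water-free electrolyte; the second by the five-fold excess of cheap acid 6, which statistically steers radical 8 into the cross product and leaves mainly a hydrocarbon dimer that should separate from the ester by polarity. The benzyl ester is not ionised and should not be oxidised at the carboxylate-covered anode, and acetone replaces the usual alcohol solvent so that the ester cannot be transesterified if the electrolyte turns basic near the end.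

**Compound list**
1 | ω-pentadecalactone (oxacyclohexadecan-2-one) | O=C1CCCCCCCCCCCCCCO1 | starting material
2 | potassium 15-hydroxypentadecanoate | [K+].[O-]C(=O)CCCCCCCCCCCCCCO | intermediate (not isolated)
3 | benzyl 15-hydroxypentadecanoate | OCCCCCCCCCCCCCCC(=O)OCc1ccccc1 | intermediate
4 | benzyl 15-oxopentadecanoate | O=CCCCCCCCCCCCCCC(=O)OCc1ccccc1 | intermediate (not isolated)
5 | 15-(benzyloxy)-15-oxopentadecanoic acid (monobenzyl pentadecanedioate) | OC(=O)CCCCCCCCCCCCCC(=O)OCc1ccccc1 | intermediate
6 | nonanoic acid | CCCCCCCCC(=O)O | starting material
7 | octyl radical | CCCCCCC[CH2] | intermediate (not isolated)
8 | 14-(benzyloxy)-14-oxotetradecyl radical | [CH2]CCCCCCCCCCCCC(=O)OCc1ccccc1 | intermediate (not isolated)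
9 | benzyl docosanoate | CCCCCCCCCCCCCCCCCCCCCC(=O)OCc1ccccc1 | target

**Totals**
Total step count: 3. Longest linear sequence: 3 steps (1 → 3 → 5 → 9); nonanoic acid 6 enters at step 3 as a commercial partner.

**Steps most likely to fail**

Step 3 (key step). What may go wrong is statistical homo-coupling of either radical at the expense of the cross-coupling, over-oxidation of the radicals to cations with loss of the chain end, coating of the anode by a waxy film, and falling current efficiency as the acid is used up. The fallback sets out from 5 and forms the same C14–C15 bond by a metal-catalysed decarboxylative coupling. Acid 5 would be condensed with N-hydroxyphthalimide (N,N'-diisopropylcarbodiimide, DMAP cat., CH2Cl2) to the redox-active ester 1-benzyl 15-(1,3-dioxoisoindolin-2-yl) pentadecanedioate F1. This would then be coupled with dioctylzinc (from octylmagnesium bromide and ZnCl2) under nickel catalysis (NiCl2·glyme, 4,4'-di-tert-butyl-2,2'-bipyridine, THF/DMF, rt), a Negishi-type decarboxylative alkyl–alkyl cross-coupling. The fallback comes back to the route at target 9.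

Step 2. What may go wrong is stalling at the aldehyde stage, or condensation of the intermediate aldehyde with unreacted alcohol followed by oxidation to a dimeric ester, both favoured when the lipophilic substrate mixes poorly with the aqueous phase. The fallback sets out from 3 and separates the two oxidation levels. Dess–Martin periodinane (CH2Cl2, NaHCO3) would give aldehyde 4, this time isolated, and a Pinnick oxidation (NaClO2, NaH2PO4, 2-methyl-2-butene, t-BuOH/H2O) would carry it to the acid. The fallback comes back to the route at 5.

Step 1. What may go wrong is incomplete ring opening, gelling of the potassium soap in DMF so that the alkylation is slow, and consumption of benzyl bromide by residual hydroxide or methanol. The fallback sets out from 1 and avoids both the carboxylate salt and the alkyl halide. Direct acid-catalysed ring-opening transesterification in a large excess of benzyl alcohol (p-TsOH cat., 90 °C; excess benzyl alcohol distilled off under vacuum) should suppress oligoester formation and give the hydroxy ester directly. The fallback comes back to the route at 3.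

**Further compounds**
F1 | step 3 | 1-benzyl 15-(1,3-dioxoisoindolin-2-yl) pentadecanedioate | O=C(CCCCCCCCCCCCCC(=O)OCc1ccccc1)ON1C(=O)c2ccccc2C1=O
F0 | step 2 | none | none
F0 | step 1 | none | none
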